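**Retrosynthetic overview**

1. The target is orsellinic acid (ring A: carboxyl on C1, hydroxyls on C2 and C4) carrying on C6 a (2'S,12'S)-2',12'-diacetoxytridecyl chain. The acid and phenols are unmasked last (tert-butyl ester, two benzyl ethers), and both acetates are installed together just before.
2. Key disconnection: the C1'–C2' bond, between the benzylic CH2 on C6 of ring A and the oxygen-bearing C2'. It is made by lithiation–borylation–oxidation: the ring-A benzyl group shifts from boron onto a sparteine-defined α-lithiated carbamate carbon of the chain, and the C–B bond is then oxidized. One operation gives the C–C bond, the C2' stereocenter and the C2'–O bond.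
3. Enabling feature: C2' is a secondary carbinol carbon bonded directly to the benzylic C1' (a 1-aryl-2-alkanol unit), so its C–O bond can be read as an oxidized C–B bond and its configuration as that of a lithiated O–CH2 group. C1' is the C6 methyl of ring A, acidified by the ortho C1 ester, which lets it carry boron.
4. Fragments: the chain carbamate comes from 9-bromononan-1-ol and (S)-propylene oxide (sets C12'); the benzylic boronate comes from orsellinic acid by esterification, benzylation and lateral lithiation–borylation.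
5. No ring is constructed: ring A is taken intact from orsellinic acid and no temporary ring is used.

Key step: step 7

Assumption: both antipodes of sparteine are taken as purchasable; the (+)-antipode is required because the (−)-antipode would give the 2'R epimer.

**Route**

Step 1
Reactants: 1 9-bromononan-1-ol
Product: 2 9-bromononyl N,N-diisopropylcarbamate
Conditions: i-Pr2NC(O)Cl, i-Pr2NEt, 4-(dimethylamino)pyridine (cat.), CH2Cl2, reflux
Reagents that add atoms: N,N-diisopropylcarbamoyl chloride, CC(C)N(C(C)C)C(Cl)=O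
Why: O-carbamoylation of a primary alcohol by a carbamoyl chloride (nucleophilic acyl substitution) should proceed cleanly, the hindered amine base leaving the primary bromide untouched.

Step 2
Reactants: 2 9-bromononyl N,N-diisopropylcarbamate; 3 (S)-2-methyloxirane
Product: 5 (S)-11-hydroxydodecyl N,N-diisopropylcarbamate, via Grignard reagent 4 (not isolated)
Conditions: Mg, THF, 40 °C; then CuI (10 mol %), 3, THF, −30 → 0 °C; aq. NH4Cl
Reagents that add atoms: none
Why: Grignard formation should tolerate the hindered N,N-diisopropylcarbamate, and copper-catalysed epoxide opening (SN2 at the unsubstituted carbon) leaves the C–O stereocenter of 3 untouched, so C11 is S.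

Step 3
Reactants: 5 (S)-11-hydroxydodecyl N,N-diisopropylcarbamate
Product: 6 (S)-11-[(tert-butyldimethylsilyl)oxy]dodecyl N,N-diisopropylcarbamate
Conditions: TBSCl, imidazole, DMF, rt
Reagents that add atoms: tert-butyldimethylsilyl chloride, CC(C)(C)[Si](C)(C)Cl
Why: Standard silylation of a secondary alcohol gives an ether that is inert to s-BuLi at −78 °C and removable later without touching esters.

Step 4
Reactants: 7 orsellinic acid (2,4-dihydroxy-6-methylbenzoic acid)
Product: 8 tert-butyl 2,4-dihydroxy-6-methylbenzoate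
Conditions: O-tert-butyl-N,N'-diisopropylisourea, CH2Cl2/THF, rt
Reagents that add atoms: O-tert-butyl-N,N'-diisopropylisourea, CC(C)N=C(NC(C)C)OC(C)(C)C
Why: Isourea esterification is an O-alkylation of the carboxylate after the acid protonates the isourea, so it should be insensitive to the ortho,ortho-hindrance, leave the far less acidic phenols free, and avoid the heat or strong acid that would decarboxylate the acid.

Step 5
Reactants: 8 tert-butyl 2,4-dihydroxy-6-methylbenzoate
Product: 9 tert-butyl 2,4-bis(benzyloxy)-6-methylbenzoate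
Conditions: BnBr, K2CO3, DMF, 60 °C
Reagents that add atoms: benzyl bromide, BrCc1ccccc1
Why: Williamson etherification of both phenols should go to completion under these conditions, the tert-butyl ester being stable to carbonate.

Step 6
Reactants: 9 tert-butyl 2,4-bis(benzyloxy)-6-methylbenzoate
Product: 12 tert-butyl 2,4-bis(benzyloxy)-6-[(4,4,5,5-tetramethyl-1,3,2-dioxaborolan-2-yl)methyl]benzoate, via benzylic lithium species 10 (not isolated), via borate complex 11 (not isolated)
Conditions: LiN(i-Pr)2, THF, −78 °C; then i-PrOBpin, −78 → 0 °C; HCl (Et2O)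
Reagents that add atoms: 2-isopropoxy-4,4,5,5-tetramethyl-1,3,2-dioxaborolane, CC(C)OB1OC(C)(C)C(C)(C)O1
Why: Lateral lithiation of the ortho-toluate (the C6 methyl is acidified by the C1 ester) followed by C-borylation with an alkoxyborane and acid collapse of the borate should give the benzylic pinacol boronate, with the hindered tert-butyl ester suppressing self-condensation.

Step 7
Reactants: 6 (S)-11-[(tert-butyldimethylsilyl)oxy]dodecyl N,N-diisopropylcarbamate; 12 tert-butyl 2,4-bis(benzyloxy)-6-[(4,4,5,5-tetramethyl-1,3,2-dioxaborolan-2-yl)methyl]benzoate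
Product: 16 tert-butyl 2,4-bis(benzyloxy)-6-[(2S,12S)-12-[(tert-butyldimethylsilyl)oxy]-2-hydroxytridecyl]benzoate, via lithiated carbamate 13 (not isolated), via boronate complex 14 (not isolated), via secondary boronic ester 15 (not isolated)
Conditions: 6 (1.3 equiv), s-BuLi, (+)-sparteine, Et2O, −78 °C, 5 h; then 12, −78 °C, 1 h; then 35 °C, 16 h; then NaBO3·4H2O, THF/H2O, rt
Reagents that add atoms: sodium perborate tetrahydrate (hydrate water omitted), [Na+].[Na+].O[B-]1(O)OO[B-](O)(O)OO1
Why: (+)-Sparteine-complexed s-BuLi should remove one enantiotopic proton of the O–CH2 group of 6 to give the configurationally stable (R)-α-lithio carbamate 13, whose carbon adds to the boron of 12 with retention to form boronate complex 14; on warming, the benzylic CH2 of ring A migrates from boron to carbon anti-periplanar to the departing carbamate (1,2-metalate rearrangement, inversion at carbon) to give the (S)-boronic ester 15, and perborate replaces boron by oxygen with retention. The closest known reaction type is the lithiation–borylation of sparteine-lithiated primary O-alkyl N,N-diisopropylcarbamates with pinacol boronic esters (a reagent-controlled Matteson-type homologation) followed by oxidation to the secondary alcohol. No ring is closed. The new C2' stereocenter is controlled by the chiral diamine alone, through the sequence retention, inversion, retention, so the remote C12' center has no influence. The step needs chemoselectivity for boron over the ester carbonyl and over the benzylic and benzyl ether protons: complexation at boron is fast at −78 °C, the tert-butyl ester is shielded by its two ortho substituents, and the mildly basic perborate oxidation should keep the new hydroxyl from lactonizing onto the ester.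

Step 8
Reactants: 16 tert-butyl 2,4-bis(benzyloxy)-6-[(2S,12S)-12-[(tert-butyldimethylsilyl)oxy]-2-hydroxytridecyl]benzoate
Product: 17 tert-butyl 2,4-bis(benzyloxy)-6-[(2S,12S)-2,12-dihydroxytridecyl]benzoate
Conditions: HF·pyridine, pyridine, THF, 0 °C → rt
Reagents that add atoms: none
Why: Fluoride-mediated Si–O cleavage under buffered, non-basic conditions generates no alkoxide, so the C2' hydroxyl should not lactonize onto the hindered ester.

Step 9
Reactants: 17 tert-butyl 2,4-bis(benzyloxy)-6-[(2S,12S)-2,12-dihydroxytridecyl]benzoate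
Product: 18 tert-butyl 2,4-bis(benzyloxy)-6-[(2S,12S)-2,12-diacetoxytridecyl]benzoate
Conditions: Ac2O, pyridine, 4-(dimethylamino)pyridine (cat.), CH2Cl2, 0 °C → rt
Reagents that add atoms: acetic anhydride, CC(=O)OC(C)=O
Why: Nucleophile-catalysed acylation of both secondary alcohols occurs at oxygen with retention at C2' and C12'.

Step 10
Reactants: 18 tert-butyl 2,4-bis(benzyloxy)-6-[(2S,12S)-2,12-diacetoxytridecyl]benzoate
Product: 19 2,4-bis(benzyloxy)-6-[(2S,12S)-2,12-diacetoxytridecyl]benzoic acid
Conditions: CF3CO2H/CH2Cl2 (1:4), 0 °C → rt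
Reagents that add atoms: none
Why: Acid-promoted alkyl–oxygen cleavage of the tert-butyl ester (loss of isobutene) should leave the secondary acetates and aryl benzyl ethers intact in dilute trifluoroacetic acid; with C2'–O already acetylated the freed acid cannot lactonize.

Step 11
Reactants: 19 2,4-bis(benzyloxy)-6-[(2S,12S)-2,12-diacetoxytridecyl]benzoic acid
Product: 20 2-[(2S,12S)-2,12-diacetoxytridecyl]-4,6-dihydroxybenzoic acid
Conditions: H2 (1 atm), Pd/C (10 wt% Pd on carbon), EtOAc, rt
Reagents that add atoms: none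
Why: Neutral hydrogenolysis of the two aryl benzyl ethers should leave the acetates, the acid and the non-benzylic C2'–O bond untouched.

**Compound list**

1 | 9-bromononan-1-ol | OCCCCCCCCCBr | starting material
2 | 9-bromononyl N,N-diisopropylcarbamate | CC(C)N(C(C)C)C(=O)OCCCCCCCCCBr | intermediate
3 | (S)-2-methyloxirane ((S)-propylene oxide) | C[C@H]1CO1 | starting material
4 | [9-(N,N-diisopropylcarbamoyloxy)nonyl]magnesium bromide | CC(C)N(C(C)C)C(=O)OCCCCCCCCC[Mg]Br | intermediate
5 | (S)-11-hydroxydodecyl N,N-diisopropylcarbamate | C[C@H](O)CCCCCCCCCCOC(=O)N(C(C)C)C(C)C | intermediate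
6 | (S)-11-[(tert-butyldimethylsilyl)oxy]dodecyl N,N-diisopropylcarbamate | C[C@H](O[Si](C)(C)C(C)(C)C)CCCCCCCCCCOC(=O)N(C(C)C)C(C)C | intermediate
7 | orsellinic acid (2,4-dihydroxy-6-methylbenzoic acid) | Cc1cc(O)cc(O)c1C(=O)O | starting material
8 | tert-butyl 2,4-dihydroxy-6-methylbenzoate | Cc1cc(O)cc(O)c1C(=O)OC(C)(C)C | intermediate
9 | tert-butyl 2,4-bis(benzyloxy)-6-methylbenzoate | Cc1cc(OCc2ccccc2)cc(OCc2ccccc2)c1C(=O)OC(C)(C)C | intermediate
10 | tert-butyl 2,4-bis(benzyloxy)-6-(lithiomethyl)benzoate | [Li]Cc1cc(OCc2ccccc2)cc(OCc2ccccc2)c1C(=O)OC(C)(C)C | intermediate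
11 | lithium [3,5-bis(benzyloxy)-2-(tert-butoxycarbonyl)benzyl](isopropoxy)(pinacolato)borate | [Li+].CC(C)O[B-]1(Cc2cc(OCc3ccccc3)cc(OCc3ccccc3)c2C(=O)OC(C)(C)C)OC(C)(C)C(C)(C)O1 | intermediate
12 | tert-butyl 2,4-bis(benzyloxy)-6-[(4,4,5,5-tetramethyl-1,3,2-dioxaborolan-2-yl)methyl]benzoate | CC1(C)OB(Cc2cc(OCc3ccccc3)cc(OCc3ccccc3)c2C(=O)OC(C)(C)C)OC1(C)C | intermediate
13 | (1R,11S)-11-[(tert-butyldimethylsilyl)oxy]-1-lithiododecyl N,N-diisopropylcarbamate (as its (+)-sparteine complex) | [Li][C@@H](OC(=O)N(C(C)C)C(C)C)CCCCCCCCC[C@H](C)O[Si](C)(C)C(C)(C)C | intermediate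
14 | lithium [3,5-bis(benzyloxy)-2-(tert-butoxycarbonyl)benzyl][(1R,11S)-11-[(tert-butyldimethylsilyl)oxy]-1-(N,N-diisopropylcarbamoyloxy)dodecyl](pinacolato)borate | [Li+].CC1(C)O[B-](Cc2cc(OCc3ccccc3)cc(OCc3ccccc3)c2C(=O)OC(C)(C)C)([C@@H](OC(=O)N(C(C)C)C(C)C)CCCCCCCCC[C@H](C)O[Si](C)(C)C(C)(C)C)OC1(C)C | intermediate
15 | tert-butyl 2,4-bis(benzyloxy)-6-[(2S,12S)-12-[(tert-butyldimethylsilyl)oxy]-2-(4,4,5,5-tetramethyl-1,3,2-dioxaborolan-2-yl)tridecyl]benzoate | CC1(C)OB([C@H](Cc2cc(OCc3ccccc3)cc(OCc3ccccc3)c2C(=O)OC(C)(C)C)CCCCCCCCC[C@H](C)O[Si](C)(C)C(C)(C)C)OC1(C)C | intermediate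
16 | tert-butyl 2,4-bis(benzyloxy)-6-[(2S,12S)-12-[(tert-butyldimethylsilyl)oxy]-2-hydroxytridecyl]benzoate | O[C@@H](CCCCCCCCC[C@H](C)O[Si](C)(C)C(C)(C)C)Cc1cc(OCc2ccccc2)cc(OCc2ccccc2)c1C(=O)OC(C)(C)C | intermediate
17 | tert-butyl 2,4-bis(benzyloxy)-6-[(2S,12S)-2,12-dihydroxytridecyl]benzoate | O[C@@H](CCCCCCCCC[C@H](C)O)Cc1cc(OCc2ccccc2)cc(OCc2ccccc2)c1C(=O)OC(C)(C)C | intermediate
18 | tert-butyl 2,4-bis(benzyloxy)-6-[(2S,12S)-2,12-diacetoxytridecyl]benzoate | CC(=O)O[C@@H](CCCCCCCCC[C@H](C)OC(C)=O)Cc1cc(OCc2ccccc2)cc(OCc2ccccc2)c1C(=O)OC(C)(C)C | intermediate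
19 | 2,4-bis(benzyloxy)-6-[(2S,12S)-2,12-diacetoxytridecyl]benzoic acid | CC(=O)O[C@@H](CCCCCCCCC[C@H](C)OC(C)=O)Cc1cc(OCc2ccccc2)cc(OCc2ccccc2)c1C(=O)O | intermediate
20 | 2-[(2S,12S)-2,12-diacetoxytridecyl]-4,6-dihydroxybenzoic acid | CC(=O)O[C@@H](CCCCCCCCC[C@H](C)OC(C)=O)Cc1cc(O)cc(O)c1C(=O)O | target

**Step count and risks**

Total step count: 11. Longest linear sequence: 8 steps (steps 4, 5, 6, 7, 8, 9, 10, 11 from orsellinic acid; equally steps 1, 2, 3, 7 to 11 from 9-bromononan-1-ol).

Steps most likely to fail: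

1. Step 7. The boronate complex 14 carries an ester-stabilized benzyl group. It may fragment by loss of that benzylic anion, or the lithiated carbamate may deprotonate the benzylic position or attack the ester, instead of undergoing clean 1,2-migration. The freed C2' hydroxyl may also lactonize onto the ester during oxidation.
   Fallback: the carboxyl carbon is left out of the coupling partner and introduced afterwards. It sets out from 6 and comes back at 19.
   - Commercial 3,5-bis(benzyloxy)benzyl bromide (BrCc1cc(OCc2ccccc2)cc(OCc2ccccc2)c1) is converted by Miyaura borylation (bis(pinacolato)diboron, KOAc, PdCl2(dppf), dioxane, 80 °C) into 2-[3,5-bis(benzyloxy)benzyl]-4,4,5,5-tetramethyl-1,3,2-dioxaborolane F1.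
   - Lithiated carbamate 13, made from 6 as in step 7, should add to F1 to give the lithium boronate complex F2, which rearranges on warming to the secondary boronic ester F3 and is oxidized with NaBO3·4H2O to (2S,12S)-1-[3,5-bis(benzyloxy)phenyl]-12-[(tert-butyldimethylsilyl)oxy]tridecan-2-ol F4.
   - HF·pyridine should give (2S,12S)-1-[3,5-bis(benzyloxy)phenyl]tridecane-2,12-diol F5, and Ac2O/pyridine the diacetate (2S,12S)-1-[3,5-bis(benzyloxy)phenyl]tridecane-2,12-diyl diacetate F6.
   - Vilsmeier–Haack formylation (POCl3, DMF, 0 → 60 °C) is expected ortho to the side chain and para to a benzyloxy group, giving (2S,12S)-1-[3,5-bis(benzyloxy)-2-formylphenyl]tridecane-2,12-diyl diacetate F7.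
   - Pinnick oxidation (NaClO2, NaH2PO4, 2-methylbut-2-ene, t-BuOH/H2O) then returns the route at acid 19.

2. Step 6. The ester-stabilized benzylic anion 10 is ambident and weakly nucleophilic. Boron trapping may be reversible or occur at oxygen, so that work-up returns 9, or the anion may condense with unreacted ester.
   Fallback: C–halogen and C–B bond formation are separated. It sets out from 9 and comes back at 12. Anion 10 (from 9 with LiN(i-Pr)2, THF, −78 °C) is added to hexachloroethane (ClC(Cl)(Cl)C(Cl)(Cl)Cl) to give tert-butyl 2,4-bis(benzyloxy)-6-(chloromethyl)benzoate F8. Copper-catalysed borylation of the benzylic chloride (bis(pinacolato)diboron, CuI (cat.), PPh3, LiOMe, DMF, rt) should then give 12.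

3. Step 4. The phenolic hydroxyls may be tert-butylated in competition with the carboxyl, or the electron-rich acid may decarboxylate before it is esterified.
   Fallback: the phenols are protected first and the tert-butyl ester is made last. It sets out from 7 and comes back at 9. Orsellinic acid 7 with BnBr (excess), K2CO3, DMF should give benzyl 2,4-bis(benzyloxy)-6-methylbenzoate F9. KOH in aqueous DMSO at 90 °C cleaves the hindered benzyl ester to 2,4-bis(benzyloxy)-6-methylbenzoic acid F10. This acid, free of phenols, is tert-butylated with O-tert-butyl-N,N'-diisopropylisourea to give 9.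

Further compounds
F1 | step 7 | 2-[3,5-bis(benzyloxy)benzyl]-4,4,5,5-tetramethyl-1,3,2-dioxaborolane | CC1(C)OB(Cc2cc(OCc3ccccc3)cc(OCc3ccccc3)c2)OC1(C)C
F2 | step 7 | lithium [3,5-bis(benzyloxy)benzyl][(1R,11S)-11-[(tert-butyldimethylsilyl)oxy]-1-(N,N-diisopropylcarbamoyloxy)dodecyl](pinacolato)borate | [Li+].CC1(C)O[B-](Cc2cc(OCc3ccccc3)cc(OCc3ccccc3)c2)([C@@H](OC(=O)N(C(C)C)C(C)C)CCCCCCCCC[C@H](C)O[Si](C)(C)C(C)(C)C)OC1(C)C
F3 | step 7 | 2-[(2S,12S)-1-[3,5-bis(benzyloxy)phenyl]-12-[(tert-butyldimethylsilyl)oxy]tridecan-2-yl]-4,4,5,5-tetramethyl-1,3,2-dioxaborolane | CC1(C)OB([C@H](Cc2cc(OCc3ccccc3)cc(OCc3ccccc3)c2)CCCCCCCCC[C@H](C)O[Si](C)(C)C(C)(C)C)OC1(C)C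
F4 | step 7 | (2S,12S)-1-[3,5-bis(benzyloxy)phenyl]-12-[(tert-butyldimethylsilyl)oxy]tridecan-2-ol | O[C@@H](CCCCCCCCC[C@H](C)O[Si](C)(C)C(C)(C)C)Cc1cc(OCc2ccccc2)cc(OCc2ccccc2)c1
F5 | step 7 | (2S,12S)-1-[3,5-bis(benzyloxy)phenyl]tridecane-2,12-diol | O[C@@H](CCCCCCCCC[C@H](C)O)Cc1cc(OCc2ccccc2)cc(OCc2ccccc2)c1
F6 | step 7 | (2S,12S)-1-[3,5-bis(benzyloxy)phenyl]tridecane-2,12-diyl diacetate | CC(=O)O[C@@H](CCCCCCCCC[C@H](C)OC(C)=O)Cc1cc(OCc2ccccc2)cc(OCc2ccccc2)c1
F7 | step 7 | (2S,12S)-1-[3,5-bis(benzyloxy)-2-formylphenyl]tridecane-2,12-diyl diacetate | CC(=O)O[C@@H](CCCCCCCCC[C@H](C)OC(C)=O)Cc1cc(OCc2ccccc2)cc(OCc2ccccc2)c1C=O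
F8 | step 6 | tert-butyl 2,4-bis(benzyloxy)-6-(chloromethyl)benzoate | ClCc1cc(OCc2ccccc2)cc(OCc2ccccc2)c1C(=O)OC(C)(C)C
F9 | step 4 | benzyl 2,4-bis(benzyloxy)-6-methylbenzoate | Cc1cc(OCc2ccccc2)cc(OCc2ccccc2)c1C(=O)OCc1ccccc1
F10 | step 4 | 2,4-bis(benzyloxy)-6-methylbenzoic acid | Cc1cc(OCc2ccccc2)cc(OCc2ccccc2)c1C(=O)O
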